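In a one-step world, substrate plus reagent giving a product, I would have needed one number, the pseudo-first-order half-life of substrate, and the spring readings put it near 1.48 h. The readings, however, looked to me like a ladder on which substrate takes up reagent to become single, double, triple and tetra adduct in turn.

| flask | substrate | reagent | remark | time |
|---|---|---|---|---|
| spring | 5 mM | 30 mM | run made earlier |  |
| dusk | 7.5 mM | 30 mM | run made earlier |  |
| theta | 10 mM | 30.0 mM |  | 50 h |
| beta | 10 mM | 30.0 mM |  | 15 h |

| run | time / h | tetra adduct / % | single product / % | triple product / % | double product / % | substrate / % |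
|---|---|---|---|---|---|---|
| spring | 1.33 | 0.4 | 37.6 | 0.1 | 10.8 | 53.0 |
| spring | 3.00 | 0 | 40.6 | 6.3 | 27.4 | 24.5 |
| spring | 8.00 | 7.5 | 18.8 | 26.5 | 44.5 | 2.0 |
| spring | 20.0 | 31.6 | 3.0 | 42.9 | 21.3 | 0.5 |
| dusk | 2.50 | 0.4 | 42.4 | 2.6 | 21.1 | 32.1 |
| dusk | 6.00 | 0.6 | 32.2 | 15.5 | 40.7 | 10.3 |
| dusk | 12.0 | 11.2 | 14.4 | 32.6 | 42.0 | 1.3 |
| dusk | 20.0 | 21.3 | 5.7 | 42.2 | 31.8 | 2.0 |

(scatter of a reading: 1 percentage point)

- the analysis behind the earlier runs scatters by 1 percentage point, standard deviation

* which of these there is most of at the end, counted by the substrate in it, theta (double product / single product / tetra adduct / triple product)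
* which of these there is most of at the end, counted by the substrate in it, beta (double product / single product / tetra adduct / triple product)
* the largest of these amounts at the end, in percent of the substrate charged, theta
* the largest of these amounts at the end, in percent of the substrate charged, beta

In the spring run substrate went first, single product still led double at 3.00 h, double led by 8.00 h, and triple led at 20.0 h with tetra adduct behind it at 31.6%. I therefore counted the mean rung, the additions per substrate charged, in the readings:

| run, time | mean rung | double | triple |
|---|---|---|---|
| spring, 8.00 h | 2.17 | 44.5% | 26.5% |
| dusk, 12.0 h | 2.41 | 42.0% | 32.6% |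
| dusk, 20.0 h | 2.81 | 31.8% | 42.2% |
| spring, 20.0 h | 3.01 | 21.3% | 42.9% |

Triple overtook double between the middle rows, so I took the crossing rung, the mean rung at which triple passes double, as 2.61. The charge in theta and beta allows 3.00 additions per substrate, above that rung, so the crossing could be reached, but when?

Dusk crossed near 16.0 h with a logarithmic-mean reagent of 18.5 mM. Taking mean reagent times hours as equal at the crossing, I reckoned that theta and beta, with 12.8 mM on the way there, should reach it at about 23.2 h. That is later than beta's 15 h and earlier than theta's 50 h, so I expected double to lead in beta and triple in theta, without reckoning amounts.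

The forecast named triple product at 42% for theta and double product at 42.5% for beta, saying “reagent nearly runs out around an average of three additions”.

The flasks gave triple product at 42.8% in theta and double product at 42.9% in beta.

    reagent + double product → triple product (k = 0.00175 L mol⁻¹ s⁻¹)
    substrate + reagent → single product (k = 0.00484 L mol⁻¹ s⁻¹)
    reagent + single product → double product (k = 0.00363 L mol⁻¹ s⁻¹)
    reagent + triple product → tetra adduct (k = 9.37 × 10⁻⁴ L mol⁻¹ s⁻¹)

With 4.8% of its reagent left, theta stood at a mean rung of 2.86, above the crossing, while beta, with 24% left, stood at 2.28, below it. A longer time turns the forecast's choice for beta wrong: at 150 h beta holds triple product at 43.7% and double product at 24.2%.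

The neighbour with 18 mM of reagent, otherwise beta, allows 1.80 additions per substrate, below the crossing, so I put double ahead of triple there. It ended with 37.7% of double product against 11.6% of triple product.

The data are simulated with constants of no real substance; scatter was added.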